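(The earlier runs and the new flask come from a simulation for substances that don't exist, and the scatter is random.)

In spring the charge of substrate, 0.010 M, stands below that of reagent, 0.0250 M, so substrate is the limiting reagent and its moles are the ones to book. The four flasks below differ in temperature, and the south run was made at 85 °C.

| flask | substrate | reagent | free catalyst | temperature | remark | time |
|---|---|---|---|---|---|---|
| south | 0.015 M | 0.025 M | 10 µM | 85 °C | run made earlier |  |
| spring | 0.010 M | 0.0250 M | 10 µM | 85 °C |  | 3.0 d |
| noon | 0.010 M | 0.0250 M | 10 µM | 25 °C |  | 3.0 d |
| winter | 0.010 M | 0.0250 M | 10 µM | 55 °C |  | 3.0 d |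
| summer | 0.010 M | 0.0250 M | 10 µM | 115 °C |  | 3.0 d |

south run (percent of the substrate charged): time / h: product / % = 4.00: 17.8; 8.00: 30.3; 10.0: 35.4; 15.0: 47.9; 20.0: 59.4

(standard deviation of a reading: 1 percentage point)

- what may be going on: reagent + free catalyst <-> catalyst intermediate A; catalyst intermediate A <-> catalyst intermediate B; free catalyst -> spent catalyst; catalyst intermediate C <-> catalyst intermediate D; substrate + catalyst intermediate B -> catalyst intermediate C; catalyst intermediate D -> free catalyst + product
- the earlier runs do not show what temperature does; that part of a forecast is a guess

* the best flask by amount of product, in percent of the substrate charged; "all alike" if 1.5 percentage points covers them all (spring / noon / winter / summer / all alike)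
* amount of product at the end, in percent of the substrate charged, spring
* amount of product at the end, in percent of the substrate charged, noon
* amount of product at the end, in percent of the substrate charged, winter
* amount of product at the end, in percent of the substrate charged, summer

The ledger for spring has three entries. The first is substrate held on the catalyst. Each catalyst holds one substrate in catalyst intermediate C or D, so this entry is at most 0.100% of the charge, against a scatter of 1 percentage point. The second is product, and each round of the catalyst takes one reagent with each substrate, so reagent still stands at 60.0% of its own charge when the substrate is used up. The third is substrate left, and this is the entry to reckon, because product follows from it by subtraction.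

The fraction left is easier to follow than the fraction made, since a pseudo-first-order flask loses the same share of what remains in each equal time. The south run leaves 40.6% after 20.0 h, which gives a constant, the logarithm of one over the fraction left divided by the time, of 0.0451 h⁻¹. The first reading gives 0.0490 h⁻¹, so the constant holds within the scatter. The carried quantity is the halving time, the time in which [substrate] falls by a factor of 2: 0.641 d. A fraction does not depend on the amount charged, so this value passes to spring, which has the same reagent, catalyst and temperature.

Spring runs 4.68 halving times, which leaves 3.90% of its substrate. The books close at about 96.1% product, though 3.0 d lies 3.60 times beyond the last reading. This halving time belongs to 85 °C, and no run shows another temperature, so it gives no figure for noon, winter or summer.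

The forecast gives spring 94%, below this reckoning (“I shade this to 94 for slow deactivation”), noon 6%, winter 40%, summer 96%, and names summer as best.

    reagent + free catalyst ⇌ catalyst intermediate A (K = 2600 L mol⁻¹, k = 4.22 L mol⁻¹ s⁻¹, Ea = 46.0 kJ mol⁻¹, ΔH = −39.0 kJ mol⁻¹)
    catalyst intermediate A ⇌ catalyst intermediate B (K = 7.59, k = 0.404 s⁻¹, Ea = 77.0 kJ mol⁻¹, ΔH = −80.0 kJ mol⁻¹)
    free catalyst → spent catalyst (k = 1.78 × 10⁻⁹ s⁻¹, Ea = 114 kJ mol⁻¹)
    catalyst intermediate C ⇌ catalyst intermediate D (K = 0.649, k = 0.00673 s⁻¹, Ea = 91.0 kJ mol⁻¹, ΔH = 5.00 kJ mol⁻¹)
    substrate + catalyst intermediate B → catalyst intermediate C (k = 0.913 L mol⁻¹ s⁻¹, Ea = 59.0 kJ mol⁻¹)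
    catalyst intermediate D → free catalyst + product (k = 0.0120 s⁻¹, Ea = 83.0 kJ mol⁻¹)
    (constants at 25 °C)

Spring ends at 94.5% product, with 5.5% of its substrate left, more than the reckoned 3.90%. The best flask is winter at 99.4%, with noon at 47.8% and summer at 18.7%. Summer's catalyst is >99.9% spent at 3.00 d. Spring reaches 50 percent conversion at 0.632 d, against the halving time of 0.641 d. Winter's own time to that conversion is 0.463 d, so its 3.0 d makes 6.48 such times, a constant halving time there gives 1.12% left, and winter holds 0.56% of its substrate.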